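Labels: ring A is the guaiacyl ring on the benzyl group at lactone C3. Ring B is the benzo ring of the dihydrobenzofuran (O1, C2, C3, C3a to C7a). Ring C is the guaiacyl ring on C2.
Cuts, in retrosynthetic order: lactone C3-CH2(ring A); the lactone acyl C-O bond; lactone C4-CH2(ring B); C2-C3 of the dihydrofuran; the C3a-C(alpha) bond of the arylacetate; the O1-CH2 ether bond to ring C.
Enabling feature: C2 and C3, the only stereocentres of the ring O1-C2-C3-C3a-C7a, are bonded to each other. C2 lies between O1 and ring C and C3 hangs on C3a, so a carbene at C3 meets a C-H bond of an ArO-CH2-Ar unit at 1,5-distance, and one new bond delivers the ring and both centres.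
Forward: the ring C bromide is put on the phenol of 5-iodovanillin and the iodide becomes an aryldiazoacetate. The dihydrofuran ring closes first and the butyrolactone second (succinate alkylation, reductive lactonisation). Ring A is attached last and three benzyl ethers fall together.
Stereochemistry: C2 and C3 come from Rh2(S-DOSP)4 matched with an (S)-lactamide ester, lactone C4 from (R)-4-benzyloxazolidinone, and lactone C3 from the C4 substituent (anti alkylation).

Key step: step 11

Assumption: the pair Rh2(S-DOSP)4 / (S)-lactamide ester is taken to give the (2S,3S)-trans ester, by analogy with closely related 2-(3,4-dialkoxybenzyloxy)-3-methoxyphenyl diazoacetates; both chiral elements are available in either mirror-image form should the sense have to be reversed.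

Step 1
Reactants: 1 4-benzyloxy-3-methoxybenzaldehyde (O-benzylvanillin)
Product: 2 4-benzyloxy-3-methoxybenzyl alcohol
Conditions: NaBH4, MeOH, 0 °C
Reagents that add atoms: none
Why: Borohydride reduction of an aromatic aldehyde is fast and leaves both aryl ethers untouched.

Step 2
Reactants: 2 4-benzyloxy-3-methoxybenzyl alcohol
Product: 3 4-benzyloxy-3-methoxybenzyl bromide
Conditions: PBr3, Et2O, 0 °C
Reagents that add atoms: phosphorus tribromide BrP(Br)Br
Why: PBr3 bromination of a benzylic alcohol (bromide displaces the phosphite ester) is routine for this electron-rich series, and the one bromide later supplies both ring C and ring A.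

Step 3
Reactants: 4 5-iodovanillin; 3 4-benzyloxy-3-methoxybenzyl bromide
Product: 5 4-[(4-benzyloxy-3-methoxybenzyl)oxy]-3-iodo-5-methoxybenzaldehyde
Conditions: K2CO3, DMF, rt
Reagents that add atoms: none
Why: Williamson ether synthesis; the acidic, flanked phenol of 4 is fully ionised by carbonate and the benzylic bromide is reactive enough to overcome the crowding.

Step 4
Reactants: 5 4-[(4-benzyloxy-3-methoxybenzyl)oxy]-3-iodo-5-methoxybenzaldehyde
Product: 6 {4-[(4-benzyloxy-3-methoxybenzyl)oxy]-3-iodo-5-methoxyphenyl}methanol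
Conditions: NaBH4, THF/MeOH, 0 °C
Reagents that add atoms: none
Why: Borohydride reduction removes the aldehyde, which would otherwise condense with malonate in step 6, and does not touch the aryl iodide.

Step 5
Reactants: 6 {4-[(4-benzyloxy-3-methoxybenzyl)oxy]-3-iodo-5-methoxyphenyl}methanol
Product: 7 tert-butyl({4-[(4-benzyloxy-3-methoxybenzyl)oxy]-3-iodo-5-methoxybenzyl}oxy)dimethylsilane
Conditions: TBSCl, imidazole, CH2Cl2, rt
Reagents that add atoms: tert-butyldimethylsilyl chloride CC(C)(C)[Si](C)(C)Cl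
Why: Imidazole-promoted silylation of a primary alcohol gives an ether that tolerates carbonate, hydroxide, DBU and hydride and can later be exchanged directly for bromide.

Step 6
Reactants: 7 tert-butyl({4-[(4-benzyloxy-3-methoxybenzyl)oxy]-3-iodo-5-methoxybenzyl}oxy)dimethylsilane; 8 dimethyl malonate
Product: 9 dimethyl 2-{2-[(4-benzyloxy-3-methoxybenzyl)oxy]-5-[(tert-butyldimethylsilyloxy)methyl]-3-methoxyphenyl}malonate
Conditions: CuI (10 mol%), 2-picolinic acid (20 mol%), Cs2CO3, 1,4-dioxane, 70 °C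
Reagents that add atoms: none
Why: Copper-catalysed arylation of a malonate with an aryl iodide (Hurtley-type coupling) is a mild, general route to arylmalonates, and the product is protected from a second arylation by its own deprotonation.

Step 7
Reactants: 9 dimethyl 2-{2-[(4-benzyloxy-3-methoxybenzyl)oxy]-5-[(tert-butyldimethylsilyloxy)methyl]-3-methoxyphenyl}malonate
Product: 11 2-{2-[(4-benzyloxy-3-methoxybenzyl)oxy]-5-[(tert-butyldimethylsilyloxy)methyl]-3-methoxyphenyl}acetic acid, via arylmalonic acid 10 (not isolated)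
Conditions: LiOH, THF/MeOH/H2O, 50 °C; 1 M HCl to pH 4, 0 °C; toluene, 90 °C
Reagents that add atoms: lithium hydroxide [Li+].[OH-]
Why: Saponification followed by thermal decarboxylation of an arylmalonic acid (the close of a malonic ester synthesis) needs only brief, weakly acidic handling that a primary silyl ether withstands.

Step 8
Reactants: 12 ethyl (S)-lactate; 13 pyrrolidine
Product: 14 (S)-2-hydroxy-1-(pyrrolidin-1-yl)propan-1-one
Conditions: neat, rt to 45 °C
Reagents that add atoms: none
Why: Aminolysis of an alpha-hydroxy ester by a nucleophilic secondary amine proceeds without added base, so the lactate stereocentre is retained.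

Step 9
Reactants: 11 2-{2-[(4-benzyloxy-3-methoxybenzyl)oxy]-5-[(tert-butyldimethylsilyloxy)methyl]-3-methoxyphenyl}acetic acid; 14 (S)-2-hydroxy-1-(pyrrolidin-1-yl)propan-1-one
Product: 15 (S)-1-oxo-1-(pyrrolidin-1-yl)propan-2-yl 2-{2-[(4-benzyloxy-3-methoxybenzyl)oxy]-5-[(tert-butyldimethylsilyloxy)methyl]-3-methoxyphenyl}acetate
Conditions: EDC·HCl, DMAP (cat.), CH2Cl2, 0 °C to rt
Reagents that add atoms: none
Why: Steglich-type carbodiimide esterification joins an unhindered arylacetic acid to a secondary alcohol under neutral conditions that spare the silyl and benzyl ethers.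

Step 10
Reactants: 15 (S)-1-oxo-1-(pyrrolidin-1-yl)propan-2-yl 2-{2-[(4-benzyloxy-3-methoxybenzyl)oxy]-5-[(tert-butyldimethylsilyloxy)methyl]-3-methoxyphenyl}acetate
Product: 16 (S)-1-oxo-1-(pyrrolidin-1-yl)propan-2-yl 2-diazo-2-{2-[(4-benzyloxy-3-methoxybenzyl)oxy]-5-[(tert-butyldimethylsilyloxy)methyl]-3-methoxyphenyl}acetate
Conditions: p-ABSA, DBU, MeCN, 0 °C to rt
Reagents that add atoms: 4-acetamidobenzenesulfonyl azide CC(=O)Nc1ccc(cc1)S(=O)(=O)N=[N+]=[N-]
Why: Regitz diazo transfer works directly on arylacetates because the benzylic ester proton is acidic enough for DBU, whereas the lactamide C-H is not.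

Step 11
Reactants: 16 (S)-1-oxo-1-(pyrrolidin-1-yl)propan-2-yl 2-diazo-2-{2-[(4-benzyloxy-3-methoxybenzyl)oxy]-5-[(tert-butyldimethylsilyloxy)methyl]-3-methoxyphenyl}acetate
Product: 17 (S)-1-oxo-1-(pyrrolidin-1-yl)propan-2-yl (2S,3S)-trans-2-(4-benzyloxy-3-methoxyphenyl)-5-[(tert-butyldimethylsilyloxy)methyl]-7-methoxy-2,3-dihydrobenzofuran-3-carboxylate
Conditions: Rh2(S-DOSP)4 [dirhodium tetrakis((S)-N-(4-dodecylbenzenesulfonyl)prolinate)] (1 mol%), degassed CH2Cl2, slow addition of 16, high dilution, rt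
Reagents that add atoms: none
Why: The catalyst expels N2 from 16, and the rhodium-bound carbene, tempered by ring B as donor and the ester as acceptor, pushes its electrophilic carbon into one C-H bond of the neighbouring ArO-CH2 group through a concerted, asynchronous three-centre transition state with hydride-shift character. The closest known reaction type is the enantioselective intramolecular C-H insertion of aryldiazoacetates into benzylic ethers, which gives 2-aryl-2,3-dihydrobenzofuran-3-carboxylates. The new C2-C3 bond completes the five-membered ring O1-C2-C3-C3a-C7a, that is insertion at the 1,5-position, for which the transition state is least strained. C2 becomes S because the prolinate pocket of the catalyst and the (S)-lactamide ester, used as a matched pair, present only one of the two diastereotopic benzylic hydrogens to the carbene. C3 becomes S in the same event because the ester turns away from ring C in the transition state, giving the trans ring, which is also the more stable isomer. The step needs site selectivity as well: the reacting C-H bond is activated by both O1 and electron-rich ring C and is the only one within reach, slow addition at high dilution suppresses carbene dimerisation and intermolecular attack on the silyl and benzyl ether CH2 groups, and minor isomers are diastereomers that chromatography removes.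

Step 12
Reactants: 17 (S)-1-oxo-1-(pyrrolidin-1-yl)propan-2-yl (2S,3S)-trans-2-(4-benzyloxy-3-methoxyphenyl)-5-[(tert-butyldimethylsilyloxy)methyl]-7-methoxy-2,3-dihydrobenzofuran-3-carboxylate
Product: 18 [(2S,3R)-2-(4-benzyloxy-3-methoxyphenyl)-5-[(tert-butyldimethylsilyloxy)methyl]-7-methoxy-2,3-dihydrobenzofuran-3-yl]methanol
Conditions: LiBH4, MeOH (2 equiv), THF, 0 °C to rt
Reagents that add atoms: none
Why: Hydride reduction of the activated alpha-acyloxyamide ester gives the hydroxymethyl group and releases the auxiliary in one operation under weakly basic conditions that avoid ring opening by retro-oxa-Michael reaction; the C3 descriptor changes from S to R only because CH2OH ranks below C2.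

Step 13
Reactants: 18 [(2S,3R)-2-(4-benzyloxy-3-methoxyphenyl)-5-[(tert-butyldimethylsilyloxy)methyl]-7-methoxy-2,3-dihydrobenzofuran-3-yl]methanol
Product: 19 (2S,3R)-2-(4-benzyloxy-3-methoxyphenyl)-3-(benzyloxymethyl)-5-[(tert-butyldimethylsilyloxy)methyl]-7-methoxy-2,3-dihydrobenzofuran
Conditions: NaH, BnBr, Bu4NI (cat.), THF, 0 °C to rt
Reagents that add atoms: benzyl bromide BrCc1ccccc1
Why: Williamson benzylation gives an ether that survives phosphonium bromide, enolates, LiBH4 and acid and leaves at the end together with the two phenolic benzyl groups.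

Step 14
Reactants: 19 (2S,3R)-2-(4-benzyloxy-3-methoxyphenyl)-3-(benzyloxymethyl)-5-[(tert-butyldimethylsilyloxy)methyl]-7-methoxy-2,3-dihydrobenzofuran
Product: 20 (2S,3R)-2-(4-benzyloxy-3-methoxyphenyl)-3-(benzyloxymethyl)-5-(bromomethyl)-7-methoxy-2,3-dihydrobenzofuran
Conditions: Ph3PBr2, CH2Cl2, 0 °C to rt; used at once
Reagents that add atoms: triphenylphosphine dibromide BrP(Br)(c1ccccc1)(c1ccccc1)c1ccccc1
Why: Direct silyl ether to bromide exchange (Appel-type oxyphosphonium pathway) transfers the silyl group to bromide and then displaces Ph3PO at the benzylic carbon under neutral conditions that leave benzyl and aryl ethers alone.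

Step 15
Reactants: 21 4-tert-butoxy-4-oxobutanoic acid (mono-tert-butyl succinate); 22 (R)-4-benzyl-1,3-oxazolidin-2-one
Product: 24 tert-butyl 4-[(4R)-4-benzyl-2-oxo-1,3-oxazolidin-3-yl]-4-oxobutanoate, via mixed pivalic anhydride 23 (not isolated)
Conditions: PivCl, Et3N, THF, -20 °C; then LiCl, 22, -20 °C to rt
Reagents that add atoms: pivaloyl chloride CC(C)(C)C(=O)Cl (its atoms are carried in 23 only)
Why: Mixed-anhydride N-acylation of an oxazolidinone in the presence of LiCl is selective for the unhindered succinyl carbonyl and needs no strong base.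

Step 16
Reactants: 24 tert-butyl 4-[(4R)-4-benzyl-2-oxo-1,3-oxazolidin-3-yl]-4-oxobutanoate; 20 (2S,3R)-2-(4-benzyloxy-3-methoxyphenyl)-3-(benzyloxymethyl)-5-(bromomethyl)-7-methoxy-2,3-dihydrobenzofuran
Product: 26 tert-butyl (3R)-4-[(4R)-4-benzyl-2-oxo-1,3-oxazolidin-3-yl]-3-{[(2S,3R)-2-(4-benzyloxy-3-methoxyphenyl)-3-(benzyloxymethyl)-7-methoxy-2,3-dihydrobenzofuran-5-yl]methyl}-4-oxobutanoate, via sodium Z-enolate 25 (not isolated)
Conditions: 24 (1.5 equiv), NaHMDS, THF, -78 °C; then 20, -78 to -30 °C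
Reagents that add atoms: none
Why: Evans asymmetric alkylation; NaHMDS removes the more acidic proton next to the imide, and in the chelated Z-enolate the (R)-benzyl group screens one face, so the benzylic bromide enters from the open face and sets the future lactone C4 as R.

Step 17
Reactants: 26 tert-butyl (3R)-4-[(4R)-4-benzyl-2-oxo-1,3-oxazolidin-3-yl]-3-{[(2S,3R)-2-(4-benzyloxy-3-methoxyphenyl)-3-(benzyloxymethyl)-7-methoxy-2,3-dihydrobenzofuran-5-yl]methyl}-4-oxobutanoate
Product: 28 (4R)-4-{[(2S,3R)-2-(4-benzyloxy-3-methoxyphenyl)-3-(benzyloxymethyl)-7-methoxy-2,3-dihydrobenzofuran-5-yl]methyl}dihydrofuran-2(3H)-one, via hydroxy tert-butyl ester 27 (not isolated)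
Conditions: LiBH4, H2O (1 equiv), Et2O/THF, 0 °C; work-up; TsOH·H2O (10 mol%), toluene, 60 °C
Reagents that add atoms: none
Why: Reductive removal of the auxiliary (LiBH4 attacks the activated exocyclic imide carbonyl but not the tert-butyl ester) frees a gamma-hydroxy ester that closes the five-membered lactone by acid-catalysed transesterification, with no bond to a stereocentre being touched.

Step 18
Reactants: 28 (4R)-4-{[(2S,3R)-2-(4-benzyloxy-3-methoxyphenyl)-3-(benzyloxymethyl)-7-methoxy-2,3-dihydrobenzofuran-5-yl]methyl}dihydrofuran-2(3H)-one; 3 4-benzyloxy-3-methoxybenzyl bromide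
Product: 30 (3R,4R)-3-(4-benzyloxy-3-methoxybenzyl)-4-{[(2S,3R)-2-(4-benzyloxy-3-methoxyphenyl)-3-(benzyloxymethyl)-7-methoxy-2,3-dihydrobenzofuran-5-yl]methyl}dihydrofuran-2(3H)-one, via lithium enolate 29 (not isolated)
Conditions: LiHMDS, THF, -78 °C; then 3, DMPU, -78 to -40 °C
Reagents that add atoms: none
Why: Diastereoselective lactone enolate alkylation; the C4 substituent blocks one face of the planar enolate, so the bromide adds anti to it and sets C3 as R in the trans relationship typical of 3,4-dibenzylbutyrolactones, which is also the more stable epimer.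

Step 19
Reactants: 30 (3R,4R)-3-(4-benzyloxy-3-methoxybenzyl)-4-{[(2S,3R)-2-(4-benzyloxy-3-methoxyphenyl)-3-(benzyloxymethyl)-7-methoxy-2,3-dihydrobenzofuran-5-yl]methyl}dihydrofuran-2(3H)-one
Product: 31 lappaol A
Conditions: H2 (1 atm), 10% Pd/C, EtOAc/EtOH, rt, stopped at full conversion
Reagents that add atoms: none
Why: Catalytic hydrogenolysis cleaves the two phenolic and the one aliphatic benzyl ether under neutral conditions at ambient pressure, under which the cyclic C2-O1 ether, the lactone and all four stereocentres should persist.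

Compound list
1 | 4-benzyloxy-3-methoxybenzaldehyde | COc1cc(C=O)ccc1OCc1ccccc1 | starting material
2 | 4-benzyloxy-3-methoxybenzyl alcohol | COc1cc(CO)ccc1OCc1ccccc1 | intermediate
3 | 4-benzyloxy-3-methoxybenzyl bromide | COc1cc(CBr)ccc1OCc1ccccc1 | intermediate
4 | 5-iodovanillin | COc1cc(C=O)cc(I)c1O | starting material
5 | 4-[(4-benzyloxy-3-methoxybenzyl)oxy]-3-iodo-5-methoxybenzaldehyde | COc1cc(C=O)cc(I)c1OCc1ccc(OCc2ccccc2)c(OC)c1 | intermediate
6 | {4-[(4-benzyloxy-3-methoxybenzyl)oxy]-3-iodo-5-methoxyphenyl}methanol | COc1cc(CO)cc(I)c1OCc1ccc(OCc2ccccc2)c(OC)c1 | intermediate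
7 | tert-butyl({4-[(4-benzyloxy-3-methoxybenzyl)oxy]-3-iodo-5-methoxybenzyl}oxy)dimethylsilane | COc1cc(CO[Si](C)(C)C(C)(C)C)cc(I)c1OCc1ccc(OCc2ccccc2)c(OC)c1 | intermediate
8 | dimethyl malonate | COC(=O)CC(=O)OC | starting material
9 | dimethyl 2-{2-[(4-benzyloxy-3-methoxybenzyl)oxy]-5-[(tert-butyldimethylsilyloxy)methyl]-3-methoxyphenyl}malonate | COC(=O)C(C(=O)OC)c1cc(CO[Si](C)(C)C(C)(C)C)cc(OC)c1OCc1ccc(OCc2ccccc2)c(OC)c1 | intermediate
10 | 2-{2-[(4-benzyloxy-3-methoxybenzyl)oxy]-5-[(tert-butyldimethylsilyloxy)methyl]-3-methoxyphenyl}malonic acid (not isolated) | OC(=O)C(C(=O)O)c1cc(CO[Si](C)(C)C(C)(C)C)cc(OC)c1OCc1ccc(OCc2ccccc2)c(OC)c1 | intermediate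
11 | 2-{2-[(4-benzyloxy-3-methoxybenzyl)oxy]-5-[(tert-butyldimethylsilyloxy)methyl]-3-methoxyphenyl}acetic acid | OC(=O)Cc1cc(CO[Si](C)(C)C(C)(C)C)cc(OC)c1OCc1ccc(OCc2ccccc2)c(OC)c1 | intermediate
12 | ethyl (S)-lactate | C[C@H](O)C(=O)OCC | starting material
13 | pyrrolidine | C1CCNC1 | starting material
14 | (S)-2-hydroxy-1-(pyrrolidin-1-yl)propan-1-one | C[C@H](O)C(=O)N1CCCC1 | intermediate
15 | (S)-1-oxo-1-(pyrrolidin-1-yl)propan-2-yl ester of acid 11 | C[C@H](OC(=O)Cc1cc(CO[Si](C)(C)C(C)(C)C)cc(OC)c1OCc1ccc(OCc2ccccc2)c(OC)c1)C(=O)N1CCCC1 | intermediate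
16 | (S)-1-oxo-1-(pyrrolidin-1-yl)propan-2-yl 2-diazo-2-{2-[(4-benzyloxy-3-methoxybenzyl)oxy]-5-[(tert-butyldimethylsilyloxy)methyl]-3-methoxyphenyl}acetate | C[C@H](OC(=O)C(=[N+]=[N-])c1cc(CO[Si](C)(C)C(C)(C)C)cc(OC)c1OCc1ccc(OCc2ccccc2)c(OC)c1)C(=O)N1CCCC1 | intermediate
17 | (S)-1-oxo-1-(pyrrolidin-1-yl)propan-2-yl (2S,3S)-trans-2-(4-benzyloxy-3-methoxyphenyl)-5-[(tert-butyldimethylsilyloxy)methyl]-7-methoxy-2,3-dihydrobenzofuran-3-carboxylate | CC(C)(C)[Si](C)(C)OCc1cc(OC)c2c(c1)[C@H](C(=O)O[C@@H](C)C(=O)N1CCCC1)[C@@H](c1ccc(OCc3ccccc3)c(OC)c1)O2 | intermediate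
18 | [(2S,3R)-2-(4-benzyloxy-3-methoxyphenyl)-5-[(tert-butyldimethylsilyloxy)methyl]-7-methoxy-2,3-dihydrobenzofuran-3-yl]methanol | CC(C)(C)[Si](C)(C)OCc1cc(OC)c2c(c1)[C@H](CO)[C@@H](c1ccc(OCc3ccccc3)c(OC)c1)O2 | intermediate
19 | (2S,3R)-2-(4-benzyloxy-3-methoxyphenyl)-3-(benzyloxymethyl)-5-[(tert-butyldimethylsilyloxy)methyl]-7-methoxy-2,3-dihydrobenzofuran | CC(C)(C)[Si](C)(C)OCc1cc(OC)c2c(c1)[C@H](COCc1ccccc1)[C@@H](c1ccc(OCc3ccccc3)c(OC)c1)O2 | intermediate
20 | (2S,3R)-2-(4-benzyloxy-3-methoxyphenyl)-3-(benzyloxymethyl)-5-(bromomethyl)-7-methoxy-2,3-dihydrobenzofuran | BrCc1cc(OC)c2c(c1)[C@H](COCc1ccccc1)[C@@H](c1ccc(OCc3ccccc3)c(OC)c1)O2 | intermediate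
21 | 4-tert-butoxy-4-oxobutanoic acid | CC(C)(C)OC(=O)CCC(=O)O | starting material
22 | (R)-4-benzyl-1,3-oxazolidin-2-one | O=C1N[C@H](Cc2ccccc2)CO1 | starting material
23 | 4-tert-butoxy-4-oxobutanoic pivalic anhydride (not isolated) | CC(C)(C)OC(=O)CCC(=O)OC(=O)C(C)(C)C | intermediate
24 | tert-butyl 4-[(4R)-4-benzyl-2-oxo-1,3-oxazolidin-3-yl]-4-oxobutanoate | CC(C)(C)OC(=O)CCC(=O)N1[C@H](Cc2ccccc2)COC1=O | intermediate
25 | sodium (Z)-enolate of imide 24 (not isolated) | [Na+].CC(C)(C)OC(=O)C/C=C(\[O-])N1[C@H](Cc2ccccc2)COC1=O | intermediate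
26 | tert-butyl (3R)-4-[(4R)-4-benzyl-2-oxo-1,3-oxazolidin-3-yl]-3-{[(2S,3R)-2-(4-benzyloxy-3-methoxyphenyl)-3-(benzyloxymethyl)-7-methoxy-2,3-dihydrobenzofuran-5-yl]methyl}-4-oxobutanoate | CC(C)(C)OC(=O)C[C@@H](Cc1cc(OC)c2c(c1)[C@H](COCc1ccccc1)[C@@H](c1ccc(OCc3ccccc3)c(OC)c1)O2)C(=O)N1[C@H](Cc2ccccc2)COC1=O | intermediate
27 | tert-butyl (3R)-3-{[(2S,3R)-2-(4-benzyloxy-3-methoxyphenyl)-3-(benzyloxymethyl)-7-methoxy-2,3-dihydrobenzofuran-5-yl]methyl}-4-hydroxybutanoate (not isolated) | CC(C)(C)OC(=O)C[C@@H](Cc1cc(OC)c2c(c1)[C@H](COCc1ccccc1)[C@@H](c1ccc(OCc3ccccc3)c(OC)c1)O2)CO | intermediate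
28 | (4R)-4-{[(2S,3R)-2-(4-benzyloxy-3-methoxyphenyl)-3-(benzyloxymethyl)-7-methoxy-2,3-dihydrobenzofuran-5-yl]methyl}dihydrofuran-2(3H)-one | O=C1C[C@@H](Cc2cc(OC)c3c(c2)[C@H](COCc2ccccc2)[C@@H](c2ccc(OCc4ccccc4)c(OC)c2)O3)CO1 | intermediate
29 | lithium enolate of lactone 28 (not isolated) | [Li+].[O-]C1=C[C@@H](Cc2cc(OC)c3c(c2)[C@H](COCc2ccccc2)[C@@H](c2ccc(OCc4ccccc4)c(OC)c2)O3)CO1 | intermediate
30 | (3R,4R)-3-(4-benzyloxy-3-methoxybenzyl)-4-{[(2S,3R)-2-(4-benzyloxy-3-methoxyphenyl)-3-(benzyloxymethyl)-7-methoxy-2,3-dihydrobenzofuran-5-yl]methyl}dihydrofuran-2(3H)-one (tri-O-benzyl lappaol A) | COc1cc(C[C@H]2C(=O)OC[C@@H]2Cc2cc(OC)c3c(c2)[C@H](COCc2ccccc2)[C@@H](c2ccc(OCc4ccccc4)c(OC)c2)O3)ccc1OCc1ccccc1 | intermediate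
31 | lappaol A, (3R,4R)-3-(4-hydroxy-3-methoxybenzyl)-4-{[(2S,3R)-2-(4-hydroxy-3-methoxyphenyl)-3-(hydroxymethyl)-7-methoxy-2,3-dihydrobenzofuran-5-yl]methyl}dihydrofuran-2(3H)-one | COc1cc(C[C@H]2C(=O)OC[C@@H]2Cc2cc(OC)c3c(c2)[C@H](CO)[C@@H](c2ccc(O)c(OC)c2)O3)ccc1O | target

Total step count: 19.
Longest linear sequence: 17 steps (steps 1 to 7, 9 to 14 and 16 to 19, from 1 to 31).

Steps most likely to fail

**Step 11.** The two diastereotopic benzylic hydrogens may be told apart poorly, or the trans preference may erode, because the 7-methoxy group next to O1 restricts the conformation of the ether side chain.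
- The fallback hands absolute control to the catalyst alone and relative control to thermodynamics.
- It sets out from acid 11. MeI and K2CO3 in DMF give methyl arylacetate F1, and p-ABSA with DBU gives methyl aryldiazoacetate F2.
- A phthaloyl-tert-leucinate catalyst, a class known for cis-selective insertion into benzylic ether C-H bonds, is used in toluene at -78 °C. The enantiomer that delivers 2S is taken to be Rh2(R-PTTL)4, dirhodium tetrakis(N-phthaloyl-(R)-tert-leucinate). It should give cis-(2S,3R) methyl ester F3.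
- NaOMe in MeOH then epimerises C3 to trans-(2S,3S) methyl ester F4.
- LiBH4 reduction comes back to the route at alcohol 18.

**Step 6.** Turnover at copper may be slow beside the bulky ortho benzyloxy group, with protodeiodination taking over.
- The fallback replaces the malonate arylation and decarboxylation by a palladium-catalysed cross-coupling of a zinc enolate (Negishi-type alpha-arylation with a Reformatsky reagent).
- It sets out from iodide 7. Commercial (2-ethoxy-2-oxoethyl)zinc bromide with Pd(dba)2 and P(t-Bu)3 in THF at rt to 50 °C should give ethyl arylacetate F5.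
- LiOH in THF/MeOH/H2O comes back to the route at acid 11, bypassing 9 and 10.

**Step 19.** Hydrogenolytic opening of the benzylic C2-O1 bond may compete with the slower cleavage of the aliphatic benzyl ether.
- The fallback gives up reduction altogether in favour of Lewis-acid dealkylation with a cation trap.
- It sets out from 30. BCl3 and pentamethylbenzene in CH2Cl2 at -78 °C should remove all three benzyl groups while aryl methyl ethers and the lactone stay intact.
- It comes back directly at 31. No compound outside the list is made on this path (F0).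

Further compounds
F1 | step 11 | methyl 2-{2-[(4-benzyloxy-3-methoxybenzyl)oxy]-5-[(tert-butyldimethylsilyloxy)methyl]-3-methoxyphenyl}acetate | COC(=O)Cc1cc(CO[Si](C)(C)C(C)(C)C)cc(OC)c1OCc1ccc(OCc2ccccc2)c(OC)c1
F2 | step 11 | methyl 2-diazo-2-{2-[(4-benzyloxy-3-methoxybenzyl)oxy]-5-[(tert-butyldimethylsilyloxy)methyl]-3-methoxyphenyl}acetate | COC(=O)C(=[N+]=[N-])c1cc(CO[Si](C)(C)C(C)(C)C)cc(OC)c1OCc1ccc(OCc2ccccc2)c(OC)c1
F3 | step 11 | methyl (2S,3R)-cis-2-(4-benzyloxy-3-methoxyphenyl)-5-[(tert-butyldimethylsilyloxy)methyl]-7-methoxy-2,3-dihydrobenzofuran-3-carboxylate | CC(C)(C)[Si](C)(C)OCc1cc(OC)c2c(c1)[C@@H](C(=O)OC)[C@@H](c1ccc(OCc3ccccc3)c(OC)c1)O2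
F4 | step 11 | methyl (2S,3S)-trans-2-(4-benzyloxy-3-methoxyphenyl)-5-[(tert-butyldimethylsilyloxy)methyl]-7-methoxy-2,3-dihydrobenzofuran-3-carboxylate | CC(C)(C)[Si](C)(C)OCc1cc(OC)c2c(c1)[C@H](C(=O)OC)[C@@H](c1ccc(OCc3ccccc3)c(OC)c1)O2
F5 | step 6 | ethyl 2-{2-[(4-benzyloxy-3-methoxybenzyl)oxy]-5-[(tert-butyldimethylsilyloxy)methyl]-3-methoxyphenyl}acetate | CCOC(=O)Cc1cc(CO[Si](C)(C)C(C)(C)C)cc(OC)c1OCc1ccc(OCc2ccccc2)c(OC)c1
F0 | step 19 | none | none
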